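The numbers of this flask stand for no real mixture; no experiment stands behind them.

Count the bound forms as one pool and ask how much substrate that pool holds at the end.

substrate 20 mM; reagent 12.0 mM; time 1.5 h

    substrate + reagent ⇌ adduct (K1 = 25.1 L mol⁻¹, k1 = 4.96 L mol⁻¹ s⁻¹)
    adduct ⇌ target (K2 = 2.03, k2 = 0.0275 s⁻¹)
    target ⇌ isomer of the product (K3 = 2.13, k3 = 0.0321 s⁻¹)

* why nothing more happens at 1.5 h, or that something still does (it is still moving / the reagent has run out first / all of the substrate has reacted / forward and back rates have come level)
* how much of the substrate has reacted by 1.5 h
* how much target there is at 1.5 h, in percent of the substrate charged
* how much isomer of the product there is at 1.5 h, in percent of the substrate charged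

- the reaction counts as stopped when no species that holds the substrate changes by six tenths of a point or more over the second half of the time
- run time (flask): 1.5 h

1. I checked the clocks first. The second step relaxes with a half-life of 0.281 min by itself, the third has a forward half-life of 0.36 min by itself, and the first, forward at the start, has 0.194 min. Each is short against 1.5 h, so I expected the flask to have come level and reckoned from constants.

2. At level, adduct, target and isomer of the product stand as 1 : 2.03 : 4.32. So I added them into c(bound) and used the total binding constant, c(bound) over free c(substrate) times free c(reagent), 185 L mol⁻¹.

3. My zero of the scale was a constant times free c(substrate) of 1, where bound and free reagent stand level. Taken on the substrate charge, the first step's constant gives 0.50, the total constant 3.69.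

4. I took two extremes. With binding complete, the reagent is the limiting reagent and conversion reaches 60.0%. With the constant of the first step in the mass balance, the quadratic gave 39.8 mM as its dissociation term and 3.51 mM bound, a conversion of 17.6%.

5. I placed the flask between them, since its total constant is larger than the first step's but finite. With 5.42 mM as the dissociation term and 37.4 mM as the sum term, the quadratic gave c(bound) = 8.22 mM. That is a conversion of 41.1%, with target 11.3% and isomer of the product 24.2%.

6. The forecast said forward and back rates have come level, with conversion 41.1%, target 11.3% and isomer of the product 24.2%, on the ground that “the flask has reached full equilibrium, with reagent and substrate both still present”. My figures were the same, and the route cost one constant and one quadratic.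

The simulation gave forward and back rates have come level, with conversion 41.1%, target 11.3% and isomer of the product 24.2%. In this flask, ten times the time left conversion at 41.1%. I then put the total binding constant to the neighbour flask with 30 mM of reagent, where it gave 55.4 mM as the sum term and c(bound) = 14.8 mM, a conversion of 73.8%, and that neighbour flask stood at 73.8%.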